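**Retrosynthetic overview**
1. Target 15 is an isomer of the 6-cinnamoylchromane-5,8-dione 13. The C3=C4 alkene and the 5,8-hydroquinone both come from a redox-neutral tautomerisation of 13.
2. Key bond C6–C(=O): an unmasked cinnamoyl anion donor (cinnamoylzirconocene chloride, from phenylacetylene and CO) is joined to the electrophilic C6–Cl carbon of chloroquinone 9.
3. The side-chain tertiary alcohol comes from a Schenck ene reaction on the prenyl tail of 7.
4. O1–C8a is closed by intramolecular chloride displacement. C4–C4a is made by radical addition of hydroborated (S)-linalool to 2,5-dichlorobenzoquinone. C2 is bought with linalool.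
5. Ring order: the carbocycle is bought as the quinone, the dihydropyran is closed in step 2, and aromatisation to the 2H-chromene occurs in step 4. The phenyl ring is bought.

Assumption: (S)-(+)-linalool (coriandrol) is bought as the single enantiomer (≥98 % ee), and the ee of 15 equals that of 1.
Chromene numbering (O1, C2 … C8a) is used throughout, with primes for the C2 side chain. No bond to the stereocentre is broken in any step. The S/R changes in the names are CIP priority changes only.

**Step 1**
Reactants: 1 (S)-linalool; 2 2,5-dichloro-1,4-benzoquinone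
Product: 5 2,5-dichloro-3-[(3S)-3-hydroxy-3,7-dimethyloct-6-en-1-yl]benzene-1,4-diol, via O,C-bis(catecholboryl) adduct of linalool 3 (not isolated), via bis(catecholborate) of the alkylated hydroquinone 4 (not isolated)
Conditions: catecholborane (2.2 equiv), RhCl(PPh3)3 (1 mol %), THF, 0 °C → rt; then 2 (1.1 equiv), DMPU (1 equiv), air (cat.), CH2Cl2, 0 °C → rt; pH 7 buffer
Reagents that add atoms: none
Why: Rh-catalysed anti-Markovnikov hydroboration takes only the monosubstituted vinyl group (the OH is masked in situ as its borate), and the B-alkylcatecholborane then passes its primary alkyl radical, in an O2-initiated chain (organoborane conjugate addition to a quinone), to one of the two equivalent C–H carbons of 2, after which tautomerisation gives the hydroquinone; the carbinol carbon is a spectator and stays (S).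

**Step 2**
Reactants: 5 2,5-dichloro-3-[(3S)-3-hydroxy-3,7-dimethyloct-6-en-1-yl]benzene-1,4-diol
Product: 7 (2S)-6-chloro-2-methyl-2-(4-methylpent-3-en-1-yl)-3,4-dihydro-2H-chromene-5,8-dione, via 2,5-dichloro-3-[(3S)-3-hydroxy-3,7-dimethyloct-6-en-1-yl]-1,4-benzoquinone 6 (not isolated)
Conditions: Ag2O (4 equiv), 4 Å MS, CH2Cl2, rt, dark
Reagents that add atoms: none
Why: Ag2O oxidises the hydroquinone to quinone 6, whose C–Cl next to the side chain is a vinylogous acid chloride within six-ring reach of the tertiary OH, so intramolecular addition–elimination (vinylic substitution, driven by AgCl precipitation) closes the dihydropyran; only the O–H bond of the carbinol breaks, so the configuration is retained.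

**Step 3**
Reactants: 7 (2S)-6-chloro-2-methyl-2-(4-methylpent-3-en-1-yl)-3,4-dihydro-2H-chromene-5,8-dione
Product: 9 (2R)-6-chloro-2-[(2E)-4-hydroxy-4-methylpent-2-en-1-yl]-2-methyl-3,4-dihydro-2H-chromene-5,8-dione, via (2R)-6-chloro-2-[(2E)-4-hydroperoxy-4-methylpent-2-en-1-yl]-2-methyl-3,4-dihydro-2H-chromene-5,8-dione 8 (not isolated)
Conditions: O2, methylene blue (1 mol %), 660 nm LED, MeCN, 0 °C; then Me2S (5 equiv), 0 °C → rt; chromatography
Reagents that add atoms: dioxygen (used as singlet oxygen), O=O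
Why: In this Schenck ene reaction 1O2 attacks only the electron-rich trisubstituted alkene (the quinone C=C bonds are too electron-poor and red light excites only the dye), and abstraction of a C2'–H moves the double bond to give the (E)-tertiary allylic hydroperoxide 8 (with roughly an equal amount of the separable secondary regioisomer), which Me2S reduces without touching the quinone; no stereocentre is made and C2 is untouched.

**Step 4**
Reactants: 9 (2R)-6-chloro-2-[(2E)-4-hydroxy-4-methylpent-2-en-1-yl]-2-methyl-3,4-dihydro-2H-chromene-5,8-dione; 10 phenylacetylene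
Product: 15 (2E)-1-{(2S)-5,8-dihydroxy-2-[(2E)-4-hydroxy-4-methylpent-2-en-1-yl]-2-methyl-2H-chromen-6-yl}-3-phenylprop-2-en-1-one, via (E)-styrylzirconocene chloride 11 (not isolated), via (E)-cinnamoylzirconocene chloride 12 (not isolated), via (2R)-6-cinnamoylchromane-5,8-dione 13 (not isolated), via (2S)-o-quinone methide tautomer 14 (not isolated)
Conditions: 10 (1.4 equiv), Cp2Zr(H)Cl (1.3 equiv), CH2Cl2, rt; CO (1 atm), rt; then 9, Pd2(dba)3 (2.5 mol %), P(2-furyl)3 (10 mol %), THF, CO (1 atm), 0 °C → rt; filter (Florisil); basic Al2O3, CH2Cl2, rt, dark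
Reagents that add atoms: carbon monoxide, [C-]#[O+]
Why: Proposed new method: hydrozirconation and CO insertion turn the alkyne into (E)-cinnamoylzirconocene chloride 12, an unmasked α,β-unsaturated acyl anion donor, so a carbonyl carbon acts as the nucleophile toward C6 of 9, itself an electrophilic β-chloro-enone (vinylogous acid chloride) carbon of C8=O, the one carbonyl not damped by the ring oxygen; oxidative addition of Pd(0) into C6–Cl, Zr→Pd acyl transfer (the CO atmosphere blocks decarbonylation) and reductive elimination give acylquinone 13 with the quinone oxidation level kept, and basic alumina then spends that level in two prototropic shifts (C4–H to O8 giving 14, then C3–H to O5) that are estimated at about 12 kcal/mol downhill and create the C3=C4 alkene and the H-bonded hydroquinone with no bond at C2 touched, the enone staying (E) from syn-hydrozirconation; the closest known reaction types are Pd-catalysed acylation of organic halides and enones with acylzirconocene chlorides, Stille/Negishi coupling of haloquinones, and the alumina- or base-induced alkylquinone → chromenol tautomerisation.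

Compound 15 is kept in the dark and at or below 25 °C, because 2H-chromenes can racemise by electrocyclic ring opening.

**Compound list**
1 | (S)-(+)-linalool, (3S)-3,7-dimethylocta-1,6-dien-3-ol | CC(C)=CCC[C@](C)(O)C=C | starting material
2 | 2,5-dichloro-1,4-benzoquinone | O=C1C=C(Cl)C(=O)C=C1Cl | starting material
3 | 2-[(3R)-3-(1,3,2-benzodioxaborol-2-yloxy)-3,7-dimethyloct-6-en-1-yl]-1,3,2-benzodioxaborole | CC(C)=CCC[C@](C)(OB1Oc2ccccc2O1)CCB1Oc2ccccc2O1 | intermediate
4 | bis(catecholborate) of 5: Bcat on the tertiary O and on the ring O flanked by Cl and H, (S) carbinol carbon | CC(C)=CCC[C@](C)(OB1Oc2ccccc2O1)CCc1c(O)c(Cl)cc(OB2Oc3ccccc3O2)c1Cl | intermediate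
5 | 2,5-dichloro-3-[(3S)-3-hydroxy-3,7-dimethyloct-6-en-1-yl]benzene-1,4-diol | CC(C)=CCC[C@](C)(O)CCc1c(O)c(Cl)cc(O)c1Cl | intermediate
6 | 2,5-dichloro-3-[(3S)-3-hydroxy-3,7-dimethyloct-6-en-1-yl]cyclohexa-2,5-diene-1,4-dione | CC(C)=CCC[C@](C)(O)CCC1=C(Cl)C(=O)C=C(Cl)C1=O | intermediate
7 | (2S)-6-chloro-2-methyl-2-(4-methylpent-3-en-1-yl)-3,4-dihydro-2H-chromene-5,8-dione | CC(C)=CCC[C@@]1(C)CCC2=C(O1)C(=O)C=C(Cl)C2=O | intermediate
8 | (2R)-6-chloro-2-[(2E)-4-hydroperoxy-4-methylpent-2-en-1-yl]-2-methyl-3,4-dihydro-2H-chromene-5,8-dione | CC(C)(OO)/C=C/C[C@@]1(C)CCC2=C(O1)C(=O)C=C(Cl)C2=O | intermediate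
9 | (2R)-6-chloro-2-[(2E)-4-hydroxy-4-methylpent-2-en-1-yl]-2-methyl-3,4-dihydro-2H-chromene-5,8-dione | CC(C)(O)/C=C/C[C@@]1(C)CCC2=C(O1)C(=O)C=C(Cl)C2=O | intermediate
10 | phenylacetylene | C#Cc1ccccc1 | starting material
11 | chlorobis(cyclopentadienyl)[(E)-2-phenylethenyl]zirconium | Cl[Zr](/C=C/c1ccccc1)(C1C=CC=C1)C1C=CC=C1 | intermediate
12 | chlorobis(cyclopentadienyl)[(E)-3-phenylprop-2-enoyl]zirconium | O=C(/C=C/c1ccccc1)[Zr](Cl)(C1C=CC=C1)C1C=CC=C1 | intermediate
13 | (2R)-2-[(2E)-4-hydroxy-4-methylpent-2-en-1-yl]-2-methyl-6-[(2E)-3-phenylprop-2-enoyl]-3,4-dihydro-2H-chromene-5,8-dione | CC(C)(O)/C=C/C[C@@]1(C)CCC2=C(O1)C(=O)C=C(C(=O)/C=C/c3ccccc3)C2=O | intermediate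
14 | (2S)-8-hydroxy-2-[(2E)-4-hydroxy-4-methylpent-2-en-1-yl]-2-methyl-6-[(2E)-3-phenylprop-2-enoyl]-2,3-dihydro-5H-chromen-5-one (o-quinone methide, C4=C4a) | CC(C)(O)/C=C/C[C@@]1(C)CC=C2C(=O)C(C(=O)/C=C/c3ccccc3)=CC(O)=C2O1 | intermediate
15 | (2E)-1-{(2S)-5,8-dihydroxy-2-[(2E)-4-hydroxy-4-methylpent-2-en-1-yl]-2-methyl-2H-chromen-6-yl}-3-phenylprop-2-en-1-one (CNP0327890.1) | CC(C)(O)/C=C/C[C@@]1(C)C=Cc2c(O)c(C(=O)/C=C/c3ccccc3)cc(O)c2O1 | target

**Step count and weak points**
Total step count: 4 (step 4 is one telescoped operation). Longest linear sequence: 4.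

Steps most likely to fail, in order of risk: 4, 1, 3.

Step 4. The acyl transfer to a haloquinone is untested. Possible side reactions are 1,2-acylation at C8=O, a second acylation of 13 at C7, and reduction of 13. The fallback sets out from 9 and comes back at 15. It uses a masked acetyl anion and builds the styryl part later by aldol chemistry. Stille coupling of 9 with tributyl(1-ethoxyvinyl)stannane (PdCl2(PPh3)2, CuI, dioxane, 60 °C) gives the 6-(1-ethoxyethenyl)chromane-5,8-dione F1. Wet silica gel with oxalic acid hydrolyses the enol ether to the 6-acetylchromane-5,8-dione F2. Basic alumina tautomerises F2 through the acetyl o-quinone methide F3 to the 6-acetyl-5,8-dihydroxy-2H-chromene F4. Claisen–Schmidt condensation of F4 with benzaldehyde (Ba(OH)2, EtOH, N2, rt, dark) gives 15.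

Step 1. The alkyl radical may attack oxygen or a C–Cl carbon of the electron-poor quinone, or the chain may be short. The fallback sets out from 1 and comes back at 6. It replaces the radical addition by a two-electron cross-coupling on a protected arene. Commercial 1,4-dichloro-2,5-dimethoxybenzene is lithiated between OMe and Cl (LDA, THF, −78 °C) and quenched with I2 to give 1,4-dichloro-2-iodo-3,6-dimethoxybenzene F5. Compound 1 is hydroborated with 9-BBN (2.1 equiv) to the O,C-bis(9-BBN) adduct F6. B-alkyl Suzuki–Miyaura coupling of F6 with F5 at the C–I bond (Pd(dppf)Cl2, K3PO4, THF/H2O) gives (3S)-1-(2,5-dichloro-3,6-dimethoxyphenyl)-3,7-dimethyloct-6-en-3-ol F7. Oxidative demethylation (CAN, or AgO/HNO3, MeCN/H2O, 0 °C) gives quinone 6, which is closed to 7 as in step 2.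

Step 3. The ene reaction is inherently about 1:1 in regiochemistry, and the hydroperoxide must be reduced next to an electrophilic chloroquinone. The fallback sets out from 7 and comes back at 9. It is an ionic, regiospecific transposition in place of the pericyclic oxygenation. Markovnikov hydroxyselenation of 7 (PhSeCl, MeCN/H2O, rt) gives the 4'-hydroxy-3'-(phenylselanyl) compound F8. Oxidation with NaIO4 (aq. THF, 0 °C) gives the selenoxide F9, whose only β-hydrogens are on C2', so syn elimination at rt gives the (E)-allylic tertiary alcohol 9.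

**Further compounds**
F1 | step 4 | (2R)-6-(1-ethoxyethenyl)-2-[(2E)-4-hydroxy-4-methylpent-2-en-1-yl]-2-methyl-3,4-dihydro-2H-chromene-5,8-dione | CC(C)(O)/C=C/C[C@@]1(C)CCC2=C(O1)C(=O)C=C(C(=C)OCC)C2=O
F2 | step 4 | (2R)-6-acetyl-2-[(2E)-4-hydroxy-4-methylpent-2-en-1-yl]-2-methyl-3,4-dihydro-2H-chromene-5,8-dione | CC(C)(O)/C=C/C[C@@]1(C)CCC2=C(O1)C(=O)C=C(C(C)=O)C2=O
F3 | step 4 | (2S)-6-acetyl-8-hydroxy-2-[(2E)-4-hydroxy-4-methylpent-2-en-1-yl]-2-methyl-2,3-dihydro-5H-chromen-5-one | CC(C)(O)/C=C/C[C@@]1(C)CC=C2C(=O)C(C(C)=O)=CC(O)=C2O1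
F4 | step 4 | 1-{(2S)-5,8-dihydroxy-2-[(2E)-4-hydroxy-4-methylpent-2-en-1-yl]-2-methyl-2H-chromen-6-yl}ethan-1-one | CC(C)(O)/C=C/C[C@@]1(C)C=Cc2c(O)c(C(C)=O)cc(O)c2O1
F5 | step 1 | 1,4-dichloro-2-iodo-3,6-dimethoxybenzene | COc1c(I)c(Cl)c(OC)cc1Cl
F6 | step 1 | 9-[(3R)-3-(9-borabicyclo[3.3.1]nonan-9-yloxy)-3,7-dimethyloct-6-en-1-yl]-9-borabicyclo[3.3.1]nonane | CC(C)=CCC[C@](C)(OB1C2CCCC1CCC2)CCB1C2CCCC1CCC2
F7 | step 1 | (3S)-1-(2,5-dichloro-3,6-dimethoxyphenyl)-3,7-dimethyloct-6-en-3-ol | CC(C)=CCC[C@](C)(O)CCc1c(OC)c(Cl)cc(OC)c1Cl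
F8 | step 3 | (2R)-6-chloro-2-[4-hydroxy-4-methyl-3-(phenylselanyl)pentyl]-2-methyl-3,4-dihydro-2H-chromene-5,8-dione (both C3' epimers) | CC(C)(O)C(CC[C@@]1(C)CCC2=C(O1)C(=O)C=C(Cl)C2=O)[Se]c1ccccc1
F9 | step 3 | (2R)-6-chloro-2-[4-hydroxy-4-methyl-3-(phenylseleninyl)pentyl]-2-methyl-3,4-dihydro-2H-chromene-5,8-dione | CC(C)(O)C(CC[C@@]1(C)CCC2=C(O1)C(=O)C=C(Cl)C2=O)[Se](=O)c1ccccc1
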